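## Retrosynthetic overview

1. The C15 acid is freed last from a 4-methoxybenzyl ester. The acrolein unit comes from organocatalytic α-methylenation of a C7–CH2CHO arm, itself unmasked from a prenyl group.
2. The two fragments are joined at C1–O by oxidative vinylogous acyloxylation of a silyl dienol ether with the free dienoic acid (trivalent-iodine umpolung; the new step, sets C1).
3. Decalin: ring A is bought as 2-methylcyclohexane-1,3-dione; ring B is closed onto it by a prolinamide-catalysed Robinson annulation with methyl vinyl ketone, which sets C5. C15 and C4 follow by Wittig homologation and oxidation, C7 by enolate prenylation.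
4. Dienoic acid: C8′ by imidazolidinone-catalysed transfer hydrogenation of 3-methylpent-2-enal, C6′ by copper-catalysed methyl addition to a nitroalkene and Nef reaction, the diene by vinylogous Horner–Wadsworth–Emmons olefination.
5. Ring order: ring A (purchased), then ring B (step 1); no other ring is made.

Atom labels: C1 (CH–O), C2, C3, C4 (CH–C15), C5 (C–CH3), C6, C7, C8 (C=O), C9 (=CH), C10; β is the face of the C5 methyl; primed numbers belong to the decadienoyl chain. Systematic names use naphthalene numbering (C1 there = C4 here, C4 = C1, C6 = C8, C7 = C7, C8a = C5).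

Assumption: 3-methylpent-2-enal is bought as an E/Z mixture (step 6 is stereoconvergent); the catalyst antipodes called for in steps 6 and 8 follow published facial models and would be confirmed by optical rotation.

## Route

Step 1
Reactants: 1 2-methylcyclohexane-1,3-dione; 2 methyl vinyl ketone
Product: 4 (S)-Wieland–Miescher ketone [(8aS)-8a-methyl-3,4,8,8a-tetrahydronaphthalene-1,6(2H,7H)-dione], via triketone 3 (not isolated)
Conditions: Et3N (1 mol%), neat, rt; then N-tosyl-(Sa)-binam-L-prolinamide [(S)-N-((Sa)-2′-(tosylamino)-1,1′-binaphthyl-2-yl)pyrrolidine-2-carboxamide] (2 mol%), PhCO2H (1 mol%), neat, rt; one recrystallisation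
Reagents that add atoms: none
Why: Michael addition followed by an enamine aldol condensation (Hajos–Parrish–Eder–Sauer–Wiechert Robinson annulation), in which the L-proline-derived enamine attacks one of the two enantiotopic ring carbonyls, closes ring B and fixes the quaternary C5 (about 94% ee before recrystallisation).

Step 2
Reactants: 4 (S)-Wieland–Miescher ketone
Product: 5 (4aS)-5-(methoxymethylidene)-4a-methyl-4,4a,5,6,7,8-hexahydronaphthalen-2(3H)-one (E/Z mixture)
Conditions: Ph3P(CH2OMe)Cl (2.5 equiv), KOtBu (2.4 equiv), THF, 0 °C → rt; aq. NH4Cl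
Reagents that add atoms: (methoxymethyl)triphenylphosphonium chloride COC[P+](c1ccccc1)(c1ccccc1)c1ccccc1.[Cl-]
Why: Wittig methoxymethylenation, in which the first equivalent of ylide stores the enone as its dienolate so that only the saturated C4 ketone is olefinated and the enone returns on work-up.

Step 3
Reactants: 5 methoxymethylidene enone
Product: 7 (1S,8aR)-8a-methyl-6-oxo-1,2,3,4,6,7,8,8a-octahydronaphthalene-1-carboxylic acid, via aldehyde 6 (not isolated)
Conditions: 2 M HCl, THF, rt; then NaH2PO4, 2-methyl-2-butene, NaClO2, t-BuOH/H2O, 0 °C → rt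
Reagents that add atoms: water O; sodium chlorite [Na+].[O-]Cl=O
Why: Enol ether hydrolysis under equilibrating acid gives the equatorial 4β-aldehyde (C4–H trans-diaxial to the C5 methyl, the thermodynamic epimer), and Pinnick oxidation then gives the acid without epimerisation.

Step 4
Reactants: 7 4β-carboxylic acid
Product: 8 4-methoxybenzyl (1S,8aR)-8a-methyl-6-oxo-1,2,3,4,6,7,8,8a-octahydronaphthalene-1-carboxylate
Conditions: 4-methoxybenzyl chloride, K2CO3, DMF, rt
Reagents that add atoms: 4-methoxybenzyl chloride COc1ccc(CCl)cc1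
Why: SN2 O-alkylation of the carboxylate gives an ester that survives base, silyl triflate and oxidants and is removed by acid in the last step.

Step 5
Reactants: 8 4-methoxybenzyl ester
Product: 9 4-methoxybenzyl (1S,7R,8aR)-8a-methyl-7-(3-methylbut-2-en-1-yl)-6-oxo-1,2,3,4,6,7,8,8a-octahydronaphthalene-1-carboxylate (7α-prenyl)
Conditions: LiN(i-Pr)2 (1.1 equiv), THF, −78 °C; prenyl bromide, −78 → −30 °C
Reagents that add atoms: prenyl bromide CC(C)=CCBr
Why: Alkylation of the kinetic cross-conjugated lithium enolate, in which the electrophile enters C7 anti to the axial C5 methyl (the 2α outcome known for steroidal 4-en-3-ones) to give the equatorial epimer, which is also the thermodynamic one.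

Step 6
Reactants: 10 (E)-3-methylpent-2-enal
Product: 11 (S)-3-methylpentanal
Conditions: (2S)-2-tert-butyl-3-methylimidazolidin-4-one trichloroacetate (20 mol%), diethyl 2,6-dimethyl-1,4-dihydropyridine-3,5-dicarboxylate (1.2 equiv), CHCl3, −30 °C; solution carried on
Reagents that add atoms: none
Why: Iminium-catalysed organocatalytic transfer hydrogenation, in which the imidazolidinone equilibrates the E/Z iminium ions and shields one face so that Hantzsch hydride adds to C3 to set C8′ as (S) (about 90% ee expected for methyl against ethyl).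

Step 7
Reactants: 11 (S)-3-methylpentanal
Product: 13 (S,E)-4-methyl-1-nitrohex-1-ene, via nitro alcohol 12 (not isolated)
Conditions: MeNO2 (5 equiv), KOtBu (10 mol%), THF/t-BuOH, 0 °C; then MsCl, Et3N, CH2Cl2, 0 °C
Reagents that add atoms: nitromethane C[N+](=O)[O-]
Why: Henry (nitroaldol) addition followed by mesylation and E1cB elimination gives the (E)-nitroalkene without touching the β-stereocentre.

Step 8
Reactants: 13 (S,E)-4-methyl-1-nitrohex-1-ene
Product: 14 (2R,4S)-2,4-dimethyl-1-nitrohexane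
Conditions: (CuOTf)2·C6H6 (1 mol%), Hoveyda-type chiral dipeptide phosphine (2.4 mol%), Me2Zn (3 equiv), toluene, −15 °C; aq. NH4Cl
Reagents that add atoms: dimethylzinc C[Zn]C
Why: Copper-catalysed asymmetric conjugate addition of Me2Zn to a nitroalkene, with the ligand antipode chosen so that methyl adds to the face giving (2R) under catalyst control over the remote (4S) centre, which sets the anti-1,3-dimethyl array.

Step 9
Reactants: 14 (2R,4S)-2,4-dimethyl-1-nitrohexane
Product: 15 (2R,4S)-2,4-dimethylhexanal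
Conditions: KOH, MeOH, 0 °C; then KMnO4, MgSO4, H2O, 0 °C, 15 min; used at once
Reagents that add atoms: potassium permanganate [K+].[O-][Mn](=O)(=O)=O
Why: Oxidative Nef reaction of the potassium nitronate, fast at 0 °C in MgSO4-buffered medium so that the new α-stereocentre is not epimerised.

Step 10
Reactants: 15 (2R,4S)-2,4-dimethylhexanal
Product: 16 ethyl (2E,4E,6R,8S)-6,8-dimethyldeca-2,4-dienoate
Conditions: triethyl 4-phosphonocrotonate, LiN(SiMe3)2, THF, −78 → 0 °C
Reagents that add atoms: triethyl 4-phosphonocrotonate CCOC(=O)/C=C/CP(=O)(OCC)OCC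
Why: Vinylogous Horner–Wadsworth–Emmons olefination gives the (2E,4E)-dienoate, and adding the aldehyde to the preformed lithium phosphonate at −78 °C keeps C6′ intact.

Step 11
Reactants: 16 ethyl dienoate
Product: 17 (2E,4E,6R,8S)-6,8-dimethyldeca-2,4-dienoic acid
Conditions: LiOH, THF/MeOH/H2O, rt; then 1 M HCl
Reagents that add atoms: lithium hydroxide [Li+].[OH-]
Why: Saponification of an unhindered ethyl ester, which cannot epimerise the ε and η stereocentres.

Step 12
Reactants: 9 7α-prenyl enone ester; 17 dienoic acid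
Product: 20 4-methoxybenzyl (1S,4R,7R,8aR)-4-{[(2E,4E,6R,8S)-6,8-dimethyldeca-2,4-dienoyl]oxy}-8a-methyl-7-(3-methylbut-2-en-1-yl)-6-oxo-1,2,3,4,6,7,8,8a-octahydronaphthalene-1-carboxylate, via silyl dienol ether 18 (not isolated), via bis(acyloxy)iodobenzene 19 (not isolated)
Conditions: TBSOTf (1.3 equiv), Et3N (1.5 equiv), CH2Cl2, 0 °C; volatiles off; then PhIO (1.1 equiv) premixed with 17 (2.2 equiv) over 4 Å sieves in CH2Cl2, BF3·OEt2 (0.2 equiv), −78 → −30 °C; aq. NaHCO3 (half of 17 recovered)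
Reagents that add atoms: none
Why: Proposed new method: umpolung vinylogous acyloxylation in which the linear silyl dienol ether attacks the BF3-activated bis(acyloxy)-λ3-iodane through C1 on the axial β face (the face taken by peracids, NBS and fluorinating agents on steroidal 3,5-dienol ethers, 6β products) and the C1-bound trivalent iodine collapses by ligand coupling with loss of PhI and retention, delivering the side-chain carboxylate to C1β and joining the fragments; the closest known reactions are the PhIO·BF3 and PhI(OAc)2 α-acyloxylations of silyl enol ethers and the peracid vinylogous Rubottom oxidation.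

Step 13
Reactants: 20 coupled prenyl ester
Product: 22 4-methoxybenzyl (1S,4R,7S,8aR)-4-{[(2E,4E,6R,8S)-6,8-dimethyldeca-2,4-dienoyl]oxy}-8a-methyl-6-oxo-7-(2-oxoethyl)-1,2,3,4,6,7,8,8a-octahydronaphthalene-1-carboxylate, via epoxide 21 (not isolated)
Conditions: mCPBA (1.1 equiv), NaHCO3, CH2Cl2, 0 °C; then H5IO6 (1.5 equiv), THF/H2O, 0 °C → rt
Reagents that add atoms: 3-chloroperoxybenzoic acid OOC(=O)c1cccc(Cl)c1
Why: Prilezhaev epoxidation picks the electron-rich trisubstituted prenyl alkene over the enone and dienoate, and periodic acid cleaves the epoxide through its diol (Malaprade cleavage) to the C7 CH2CHO arm and acetone.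

Step 14
Reactants: 22 keto aldehyde
Product: 23 4-methoxybenzyl (1S,4R,7S,8aR)-4-{[(2E,4E,6R,8S)-6,8-dimethyldeca-2,4-dienoyl]oxy}-8a-methyl-6-oxo-7-(3-oxoprop-1-en-2-yl)-1,2,3,4,6,7,8,8a-octahydronaphthalene-1-carboxylate
Conditions: 37% aq. CH2O (1.2 equiv), pyrrolidine (10 mol%), propionic acid (10 mol%), i-PrOH, 45 °C
Reagents that add atoms: formaldehyde C=O
Why: Organocatalytic α-methylenation of the aldehyde (enamine Mannich condensation then amine elimination) touches only the aldehyde α-CH2 and leaves C7 in its equatorial α configuration.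

Step 15
Reactants: 23 4-methoxybenzyl ester of the target
Product: 24 (1S,4R,7S,8aR)-4-{[(2E,4E,6R,8S)-6,8-dimethyldeca-2,4-dienoyl]oxy}-8a-methyl-6-oxo-7-(3-oxoprop-1-en-2-yl)-1,2,3,4,6,7,8,8a-octahydronaphthalene-1-carboxylic acid (CNP0137278.2)
Conditions: CF3CO2H/CH2Cl2 (1:5), anisole (5 equiv), 0 °C, 30 min
Reagents that add atoms: none
Why: Acidolysis of the 4-methoxybenzyl ester (SN1 cleavage, cation trapped by anisole in a Friedel–Crafts alkylation) frees the C15 acid while the allylic dienoate, the enone and the enal are stable to brief cold acid.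

## Compound list

1 | 2-methylcyclohexane-1,3-dione | CC1C(=O)CCCC1=O | starting material
2 | methyl vinyl ketone (but-3-en-2-one) | CC(=O)C=C | starting material
3 | 2-methyl-2-(3-oxobutyl)cyclohexane-1,3-dione | CC(=O)CCC1(C)C(=O)CCCC1=O | intermediate
4 | (S)-Wieland–Miescher ketone, (8aS)-8a-methyl-3,4,8,8a-tetrahydronaphthalene-1,6(2H,7H)-dione | O=C1CC[C@@]2(C)C(=C1)CCCC2=O | intermediate
5 | (4aS)-5-(methoxymethylidene)-4a-methyl-4,4a,5,6,7,8-hexahydronaphthalen-2(3H)-one, E/Z mixture | O=C1CC[C@@]2(C)C(=C1)CCCC2=COC | intermediate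
6 | (1S,8aR)-8a-methyl-6-oxo-1,2,3,4,6,7,8,8a-octahydronaphthalene-1-carbaldehyde (4β-CHO) | O=C1CC[C@@]2(C)C(=C1)CCC[C@@H]2C=O | intermediate
7 | (1S,8aR)-8a-methyl-6-oxo-1,2,3,4,6,7,8,8a-octahydronaphthalene-1-carboxylic acid | O=C1CC[C@@]2(C)C(=C1)CCC[C@@H]2C(=O)O | intermediate
8 | 4-methoxybenzyl (1S,8aR)-8a-methyl-6-oxo-1,2,3,4,6,7,8,8a-octahydronaphthalene-1-carboxylate | O=C1CC[C@@]2(C)C(=C1)CCC[C@@H]2C(=O)OCc3ccc(OC)cc3 | intermediate
9 | 4-methoxybenzyl (1S,7R,8aR)-8a-methyl-7-(3-methylbut-2-en-1-yl)-6-oxo-1,2,3,4,6,7,8,8a-octahydronaphthalene-1-carboxylate (7α-prenyl) | CC(C)=CC[C@@H]1C[C@@]2(C)C(=CC1=O)CCC[C@@H]2C(=O)OCc3ccc(OC)cc3 | intermediate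
10 | (E)-3-methylpent-2-enal | CC/C(C)=C/C=O | starting material
11 | (S)-3-methylpentanal | O=CC[C@@H](C)CC | intermediate
12 | (4S)-4-methyl-1-nitrohexan-2-ol, C2 epimers | [O-][N+](=O)CC(O)C[C@@H](C)CC | intermediate
13 | (S,E)-4-methyl-1-nitrohex-1-ene | [O-][N+](=O)/C=C/C[C@@H](C)CC | intermediate
14 | (2R,4S)-2,4-dimethyl-1-nitrohexane | [O-][N+](=O)C[C@H](C)C[C@@H](C)CC | intermediate
15 | (2R,4S)-2,4-dimethylhexanal | O=C[C@H](C)C[C@@H](C)CC | intermediate
16 | ethyl (2E,4E,6R,8S)-6,8-dimethyldeca-2,4-dienoate | CCOC(=O)/C=C/C=C/[C@H](C)C[C@@H](C)CC | intermediate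
17 | (2E,4E,6R,8S)-6,8-dimethyldeca-2,4-dienoic acid | OC(=O)/C=C/C=C/[C@H](C)C[C@@H](C)CC | intermediate
18 | 4-methoxybenzyl (1S,7R,8aR)-6-[(tert-butyldimethylsilyl)oxy]-8a-methyl-7-(3-methylbut-2-en-1-yl)-1,2,3,7,8,8a-hexahydronaphthalene-1-carboxylate (silyl dienol ether) | CC(C)=CC[C@@H]1C[C@@]2(C)C(=CCC[C@@H]2C(=O)OCc3ccc(OC)cc3)C=C1O[Si](C)(C)C(C)(C)C | intermediate
19 | phenyl-λ3-iodanediyl bis[(2E,4E,6R,8S)-6,8-dimethyldeca-2,4-dienoate] | c1ccccc1I(OC(=O)/C=C/C=C/[C@H](C)C[C@@H](C)CC)OC(=O)/C=C/C=C/[C@H](C)C[C@@H](C)CC | intermediate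
20 | 4-methoxybenzyl (1S,4R,7R,8aR)-4-{[(2E,4E,6R,8S)-6,8-dimethyldeca-2,4-dienoyl]oxy}-8a-methyl-7-(3-methylbut-2-en-1-yl)-6-oxo-1,2,3,4,6,7,8,8a-octahydronaphthalene-1-carboxylate | CC(C)=CC[C@@H]1C[C@@]2(C)C(=CC1=O)[C@H](OC(=O)/C=C/C=C/[C@H](C)C[C@@H](C)CC)CC[C@@H]2C(=O)OCc3ccc(OC)cc3 | intermediate
21 | 4-methoxybenzyl (1S,4R,7S,8aR)-4-{[(2E,4E,6R,8S)-6,8-dimethyldeca-2,4-dienoyl]oxy}-7-[(3,3-dimethyloxiran-2-yl)methyl]-8a-methyl-6-oxo-1,2,3,4,6,7,8,8a-octahydronaphthalene-1-carboxylate, epoxide epimers | CC1(C)OC1C[C@@H]2C[C@@]3(C)C(=CC2=O)[C@H](OC(=O)/C=C/C=C/[C@H](C)C[C@@H](C)CC)CC[C@@H]3C(=O)OCc4ccc(OC)cc4 | intermediate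
22 | 4-methoxybenzyl (1S,4R,7S,8aR)-4-{[(2E,4E,6R,8S)-6,8-dimethyldeca-2,4-dienoyl]oxy}-8a-methyl-6-oxo-7-(2-oxoethyl)-1,2,3,4,6,7,8,8a-octahydronaphthalene-1-carboxylate | O=CC[C@@H]1C[C@@]2(C)C(=CC1=O)[C@H](OC(=O)/C=C/C=C/[C@H](C)C[C@@H](C)CC)CC[C@@H]2C(=O)OCc3ccc(OC)cc3 | intermediate
23 | 4-methoxybenzyl (1S,4R,7S,8aR)-4-{[(2E,4E,6R,8S)-6,8-dimethyldeca-2,4-dienoyl]oxy}-8a-methyl-6-oxo-7-(3-oxoprop-1-en-2-yl)-1,2,3,4,6,7,8,8a-octahydronaphthalene-1-carboxylate | C=C(C=O)[C@@H]1C[C@@]2(C)C(=CC1=O)[C@H](OC(=O)/C=C/C=C/[C@H](C)C[C@@H](C)CC)CC[C@@H]2C(=O)OCc3ccc(OC)cc3 | intermediate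
24 | (1S,4R,7S,8aR)-4-{[(2E,4E,6R,8S)-6,8-dimethyldeca-2,4-dienoyl]oxy}-8a-methyl-6-oxo-7-(3-oxoprop-1-en-2-yl)-1,2,3,4,6,7,8,8a-octahydronaphthalene-1-carboxylic acid | C=C(C=O)[C@@H]1C[C@@]2(C)C(=CC1=O)[C@H](OC(=O)/C=C/C=C/[C@H](C)C[C@@H](C)CC)CC[C@@H]2C(=O)O | target

## Step count and risks

Total steps: 15. Longest linear sequence: 10 (steps 6–11, then 12–15); the decalin arm is 9 (steps 1–5, then 12–15).

**Step 12 (the proposed new reaction).** It may give attack at C9 instead of C1, the 1α epimer, or oxidation of the prenyl alkene or the anisyl ring. Half of the acid 17 is used as the leaving ligand and is recovered. The fallback uses known chemistry and sets out from 9. The silyl dienol ether 18 is made as in step 12 and oxidised with mCPBA (1.0 equiv, NaHCO3, CH2Cl2, −78 °C; vinylogous Rubottom oxidation with the axial 6β-type attack documented for steroidal dienol ethers). This gives 4-methoxybenzyl (1S,4R,7R,8aR)-4-hydroxy-8a-methyl-7-(3-methylbut-2-en-1-yl)-6-oxo-1,2,3,4,6,7,8,8a-octahydronaphthalene-1-carboxylate F6. Yamaguchi esterification of F6 with 17 (2,4,6-trichlorobenzoyl chloride, Et3N, then DMAP, toluene) comes back to the route at 20.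

**Step 2 (Wittig on a keto-enone).** Enolisation of either ketone or attack at the enone carbonyl may lower the yield. The fallback sets out from 4. Ethane-1,2-dithiol with TsOH in AcOH masks only the enone carbonyl, giving the (S)-Wieland–Miescher ketone C8 dithioketal F1. The same Wittig reagent then gives the methoxymethylidene dithioketal F2, and 2 M HCl in THF gives the 4β-carbaldehyde dithioketal F3. MeI and CaCO3 in aqueous MeCN at 50 °C remove the dithiolane, and the route is rejoined at 6, which is oxidised as in the second half of step 3.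

**Step 8 (catalyst-controlled methyl addition).** The diastereomer ratio or the conversion of an aliphatic nitroalkene with Me2Zn may be poor. The fallback sets out from 11. Wittig methylenation (Ph3P=CH2, THF) gives (S)-4-methylhex-1-ene F4. Zirconium-catalysed asymmetric carboalumination follows (Me3Al, (NMI)2ZrCl2 with NMI = 1-neomenthylindenyl in the antipode giving 2R, methylaluminoxane (MeAlO)n, CH2Cl2; then O2) and gives (2R,4S)-2,4-dimethylhexan-1-ol F5. Dess–Martin oxidation of F5 comes back to the route at 15.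

## Further compounds

F1 | step 2 | (S)-Wieland–Miescher ketone C8 ethane-1,2-diyl dithioketal (C4 ketone free) | C12(SCCS1)CC[C@@]3(C)C(=C2)CCCC3=O
F2 | step 2 | C4 methoxymethylidene dithioketal (E/Z) | C12(SCCS1)CC[C@@]3(C)C(=C2)CCCC3=COC
F3 | step 2 | 4β-carbaldehyde dithioketal | C12(SCCS1)CC[C@@]3(C)C(=C2)CCC[C@@H]3C=O
F4 | step 8 | (S)-4-methylhex-1-ene | C=CC[C@@H](C)CC
F5 | step 8 | (2R,4S)-2,4-dimethylhexan-1-ol | OC[C@H](C)C[C@@H](C)CC
F6 | step 12 | 4-methoxybenzyl (1S,4R,7R,8aR)-4-hydroxy-8a-methyl-7-(3-methylbut-2-en-1-yl)-6-oxo-1,2,3,4,6,7,8,8a-octahydronaphthalene-1-carboxylate | CC(C)=CC[C@@H]1C[C@@]2(C)C(=CC1=O)[C@H](O)CC[C@@H]2C(=O)OCc3ccc(OC)cc3
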